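The constants, given at 90 °C, make G a reversible store: D, L and X give X and G with an equilibrium constant of 6.2 M⁻¹ there and 4.47 M⁻¹ in teal, while Q carries L off to Z and pairs of D leave irreversibly as D2.

| setting | grey | amber | teal | ochre |
|---|---|---|---|---|
| D | 37 mM | 37 mM | 37 mM | 37 mM |
| L | 66.6 mM | 66.6 mM | 66.6 mM | 66.6 mM |
| Q | 74.0 mM | 74.0 mM | 74.0 mM | 74.0 mM |
| X | 1.9 mM | 1.9 mM | 1.9 mM | 1.9 mM |
| temperature | 90 °C | 70 °C | 50 °C |  |
| time | 30 h | 30 h | 30 h | 30 h |
| remark |  |  |  | at 50 °C until 15 h, from then on at 90 °C |

1. the flask with the highest amount of G, in percent of the D charged ("all alike" if they lie within 1.5 percentage points) (grey / amber / teal / ochre / all alike)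
2. final G, as a percentage of the D charged, in grey
3. final G, as a percentage of the D charged, in amber
4. final G, as a percentage of the D charged, in teal
5. final G, as a percentage of the D charged, in ochre

- percent here means D units held: one D2 counts as two
- for a step with 2 of a species take k times the square, and two of it per event
- the list of constants is for 90 °C, to be carried to other temperatures by the activation energies and enthalpies

    D + L + X ⇌ X + G (K1 = 6.2 M⁻¹, k1 = 19.6 M⁻² min⁻¹, Ea1 = 54.0 kJ mol⁻¹, ΔH1 = 8.00 kJ mol⁻¹)
    Q + L + X → X + Z (k2 = 5.29 M⁻² min⁻¹, Ea2 = 58.0 kJ mol⁻¹)
    2 D → D2 (k3 = 0.0831 M⁻¹ min⁻¹, Ea3 = 73.0 kJ mol⁻¹)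
    (constants at 90 °C)

X stands on both sides of the reversible step, so at pre-equilibrium G over free D equals K times free L. In teal, at the charged L, that product is 0.297. I carry this product, K times free L, as the holding ratio, the G that stands per free D once the reversible step has relaxed.

Does it relax in teal? The reversible step has the lower activation energy by 4.00 kJ mol⁻¹, so dividing its constant by the factor 11 of the Q step undervalues it. Even so, the first half-life of D by dimerisation is 54.0 h, and the relaxation half-life of the reversible step comes to 11.5 h, which is shorter than that half-life of D.

I then replace the falling curves by means. With Q held at its charge, the Q step takes 12.4% of the L in teal, which lowers the ratio to 0.261. Dimerisation sees free D, a share of the pool D plus G set by that ratio. Its second-order term, 0.555 for the bare pool, therefore leaves a pool of 74.1% of the charge. That gives G of 15.3%, but this G binds L too, and counting that loss lowers the ratio to 0.235. My figure for teal is therefore 14.1%.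

The forecast names teal, with 1.7% in grey, 6.8% in amber, 14.3% in teal and 3.8% in ochre, on the ground that “heat loses G and the coolest flask keeps the most”.

The flasks give 2.14% in grey, 8.32% in amber, 14.0% in teal and 5.25% in ochre, so teal holds more G than the others.

In teal the relaxation half-life of the reversible step at 30.0 h is 9.48 h, shorter than the run, and the holding ratio on the remaining 82% of L is 0.244, which on the remaining 57% of D gives 13.9% where the flask holds 14.0%. Grey, with 6.20 M⁻¹ and 41% of its L left, has a holding ratio of 0.171, which on its 11% of free D gives 1.83% where the flask holds 2.14%, while D2 stands at 87.2% of the charge.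

The constants are invented.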